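The seven-membered ring is cut at C1. Its other six carbons, C5–C6–C7–C8–C9–C10, carry the isopropyl group (C7), the ester oxygen (C8) and the methyl group (C10) and form the oxygenated p-menthane ring of (R)-carvone. The key step inserts C1 between C5 and C10 in one operation: methylene transfer to a regiodefined enol silane and iron-mediated cleavage of the shared C5–C10 bond enlarge the cyclohexane to the β-methyl cycloheptenone. The precursor is the triethylsilyl enol ether of the cis 8-silyloxy-7-isopropyl cyclohexanone. The cyclopentane is then annulated onto C1 and C5, and C10, C1 and C5 are set by relay from the C8 hydroxyl.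

Key step: step 7

Remark: guaiane numbering is used for every intermediate (C1 and C5 ring fusion, C2–C4 in the five-membered ring, C6–C10 in the seven-membered ring, C14 on C10, C15 on C4); β is the face of the C7 isopropyl group and α the opposite face, so the target is the 1αH,5βH,7αH compound with the 8β-ester, the 10β-hydroxyl and the 3α,4α-epoxide.

Step 1
Reactants: 1 (R)-carvone
Product: 2 (R)-carvotanacetone
Conditions: H2 (1 atm), RhCl(PPh3)3 (cat.), benzene, rt
Reagents that add atoms: none
Why: Homogeneous hydrogenation with Wilkinson's catalyst should saturate the unhindered 1,1-disubstituted isopropenyl alkene and leave the trisubstituted conjugated alkene and the C7 stereocentre untouched.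

Step 2
Reactants: 2 (R)-carvotanacetone
Product: 4 (4R,5R)-4-hydroxy-2-methyl-5-(propan-2-yl)cyclohex-2-en-1-one (hydroxyl trans to isopropyl), via trimethylsilyl dienol ether 3 (not isolated)
Conditions: MeMgBr, FeCl3 (cat.), Et2O, −20 °C; TMSCl, Et3N, DMPU; mCPBA, NaHCO3, CH2Cl2, −20 °C; aq. citric acid
Reagents that add atoms: mCPBA, OOC(=O)c1cccc(Cl)c1
Why: The iron-catalysed methylmagnesium bromide base (Kharasch reagent) should deprotonate the γ-carbon C8 to the through-conjugated dienolate, and peracid epoxidation of its silyl ether at the remote C8=C9 bond (vinylogous Rubottom oxidation) on the face anti to the neighbouring C7 isopropyl group, followed by collapse to the enone, should set C8 as the alcohol trans to isopropyl.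

Step 3
Reactants: 4 trans γ-hydroxy enone
Product: 5 (1S,6R)-3-methyl-4-oxo-6-(propan-2-yl)cyclohex-2-en-1-yl 4-nitrobenzoate (ester cis to isopropyl)
Conditions: 4-nitrobenzoic acid, PPh3, DIAD, THF, 0 °C to rt
Reagents that add atoms: 4-nitrobenzoic acid, OC(=O)c1ccc(cc1)[N+](=O)[O-]
Why: Mitsunobu esterification displaces the activated C8 oxygen by SN2 with inversion, and the acidic 4-nitrobenzoic acid is the partner that works on hindered menthol-type alcohols, so the C8 oxygen ends cis (β) to the C7 isopropyl group.

Step 4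
Reactants: 5 cis 4-nitrobenzoate
Product: 6 (4S,5R)-4-hydroxy-2-methyl-5-(propan-2-yl)cyclohex-2-en-1-one (hydroxyl cis to isopropyl)
Conditions: K2CO3 (cat.), MeOH, 0 °C
Reagents that add atoms: none
Why: Carbonate-catalysed transesterification attacks the activated aryl ester at its acyl carbon, so the C8–O bond and its configuration are retained, and the low temperature keeps the γ-hydroxy enone from base-induced isomerisation.

Step 5
Reactants: 6 cis γ-hydroxy enone
Product: 7 (4S,5R)-4-(tert-butyldimethylsilyloxy)-2-methyl-5-(propan-2-yl)cyclohex-2-en-1-one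
Conditions: TBSCl, imidazole, DMF, rt
Reagents that add atoms: tert-butyldimethylsilyl chloride, CC(C)(C)[Si](C)(C)Cl
Why: Imidazole-promoted silylation of the secondary alcohol gives a silyl ether that is a poor leaving group and should survive the Lewis-acidic and basic steps that follow; no stereocentre is touched.

Step 6
Reactants: 7 cis silyloxy enone
Product: 8 triethylsilyl enol ether of (4R,5R)-4-(tert-butyldimethylsilyloxy)-2-methyl-5-(propan-2-yl)cyclohexanone (cis), enol double bond C5=C10
Conditions: Et3SiH, RhCl(PPh3)3 (cat.), THF, 50 °C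
Reagents that add atoms: triethylsilane, CC[SiH](CC)CC
Why: Rhodium-catalysed 1,4-hydrosilylation of the enone puts silicon on oxygen and hydride on C9, so the enol double bond is formed only between C5 and the methyl-bearing C10, a regiochemistry that enolisation of the saturated ketone could not guarantee.

Step 7
Reactants: 8 triethylsilyl enol ether; 9 diiodomethane
Product: 12 (5R,6R)-5-(tert-butyldimethylsilyloxy)-3-methyl-6-(propan-2-yl)cyclohept-2-en-1-one, via siloxycyclopropane 10 (not isolated), via β-chloro ketone 11 (not isolated)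
Conditions: Et2Zn, 9, CH2Cl2, 0 °C to rt, aq. NH4Cl work-up; FeCl3, pyridine, DMF, 0 °C to rt; NaOAc, MeOH, reflux
Reagents that add atoms: diiodomethane (9), ICI
Why: The zinc carbenoid EtZnCH2I (Furukawa variant of the Simmons–Smith reaction) transfers methylene to the electron-rich tetrasubstituted enol silane C5=C10 and forms the C1–C5 and C1–C10 bonds of cyclopropane 10; FeCl3 (trivalent iron) then oxidises the siloxycyclopropane by one electron, the oxygen-centred radical cleaves the internal C5–C10 bond to the C5 ketone and the tertiary C10 radical, and chlorine transfer from a second FeCl3 gives 11 and divalent iron. NaOAc then removes HCl through the C1 enolate to give the conjugated β-methyl enone. The closest known reaction type is the Ito–Saegusa ring expansion of cyclic silyl enol ethers to the homologous 2-cycloalkenones. The three-membered ring closes by concerted syn [2+1] methylene transfer, and the seven-membered ring arises by ring enlargement (six to seven) through scission of the bond shared by both rings, not by cyclisation. The two cyclopropane stereocentres are transient and end as sp2 or achiral carbons, so no stereocentre is formed, and C7 and C8 are remote from every bond that changes. The selectivity needed is regiochemical: the enol silane from step 6 fixes insertion between C5 and C10, fragmentation toward the tertiary radical secures cleavage of the internal bond over the C1–C5 bond, and the acidity of the C1 hydrogens directs elimination into conjugation.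

Step 8
Reactants: 12 cycloheptenone; 13 1-bromobutan-2-one
Product: 16 (5R,6R)-5-(tert-butyldimethylsilyloxy)-3-methyl-2-(2-oxobutyl)-6-(propan-2-yl)cyclohept-2-en-1-one, via pyrrolidine dienamine 14 (not isolated), via iminium bromide 15 (not isolated)
Conditions: pyrrolidine, TsOH (cat.), toluene, reflux, Dean–Stark; 13, MeCN, rt to 60 °C; H2O, AcOH–NaOAc, 60 °C
Reagents that add atoms: 1-bromobutan-2-one (13), CCC(=O)CBr; water, O
Why: Stork enamine alkylation: the through-conjugated pyrrolidine dienamine is alkylated by the reactive α-bromo ketone at its α-carbon C1 and stops at monoalkylation without strong base, and hydrolysis returns the C5 ketone with the C1=C10 bond in conjugation, so no stereocentre is created at C1 at this stage.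

Step 9
Reactants: 16 enone diketone
Product: 17 8β-(tert-butyldimethylsilyloxy)-7αH-guaia-1(10),4-dien-3-one
Conditions: KOH, MeOH, rt
Reagents that add atoms: none
Why: Intramolecular aldol condensation of the 1,4-diketone: the C4 enolate of the side-chain ketone adds to the C5 carbonyl and dehydration closes the cyclopentenone, and because base funnels every C1-deconjugated tautomer to the fully conjugated C3=O/C4=C5/C1=C10 dienone, the outcome is under thermodynamic control and C1 stays sp2.

Step 10
Reactants: 17 silyloxy dienone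
Product: 18 8β-hydroxy-7αH-guaia-1(10),4-dien-3-one
Conditions: TBAF, AcOH, THF, rt
Reagents that add atoms: none
Why: Fluoride-mediated desilylation cleaves the Si–O bond, and acetic acid buffering keeps the medium from enolising the dienone toward C9; no stereocentre changes.

Step 11
Reactants: 18 hydroxy dienone
Product: 19 1β,10β-epoxy-8β-hydroxy-7αH-guai-4-en-3-one
Conditions: VO(acac)2 (cat.), t-BuOOH, toluene, 0 °C to rt
Reagents that add atoms: tert-butyl hydroperoxide, CC(C)(C)OO
Why: Vanadium-catalysed hydroxyl-directed epoxidation: the homoallylic C8 hydroxyl binds the vanadium peroxide and delivers oxygen to the nearby, more electron-rich γ,δ-alkene C1=C10 on its own β face, which fixes C10 (oxygen β, methyl α) and places the C1–O bond β.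

Step 12
Reactants: 19 epoxy enone
Product: 20 8β,10β-dihydroxy-1αH,7αH-guai-4-en-3-one
Conditions: Pd2(dba)3·CHCl3 (cat.), n-Bu3P, HCO2H, Et3N, 1,4-dioxane, rt
Reagents that add atoms: none
Why: Palladium-catalysed formate hydrogenolysis of an alkenyl oxirane: zerovalent palladium ionises the allylic C1–O bond from the α face (anti to oxygen) to a π-allyl complex over C1–C5–C4, and the hydride formed by decarboxylation of formate passes from palladium to the terminus remote from the carbonyl, C1, on that same α face, so H1 ends trans to the retained 10β-hydroxyl (net inversion at C1) and the C4=C5 enone is kept.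

Step 13
Reactants: 20 dihydroxy enone
Product: 21 8β-(tert-butyldimethylsilyloxy)-10β-hydroxy-1αH,7αH-guai-4-en-3-one
Conditions: TBSCl, imidazole, DMF, rt
Reagents that add atoms: tert-butyldimethylsilyl chloride, CC(C)(C)[Si](C)(C)Cl
Why: Silylation with TBSCl and imidazole is selective for the secondary C8 hydroxyl over the tertiary C10 hydroxyl and masks it against triflation in the next step.

Step 14
Reactants: 21 silyloxy hydroxy enone
Product: 23 8β-(tert-butyldimethylsilyloxy)-10β-hydroxy-1αH,5βH,7αH-guai-3-en-3-yl trifluoromethanesulfonate, via dilithium enolate alkoxide 22 (not isolated)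
Conditions: Li, NH3 (l), THF, −78 °C; isoprene; NH3 removed; PhNTf2, THF, −78 °C to 0 °C
Reagents that add atoms: N-phenylbis(trifluoromethanesulfonimide), O=S(=O)(N(c1ccccc1)S(=O)(=O)C(F)(F)F)C(F)(F)F
Why: Dissolving-metal (Birch-type) conjugate reduction of the cyclopentenone protonates the β-carbanion at C5 anti to H1, with the neighbouring β-oriented C10 hydroxyl as internal proton source, to give the trans ring fusion (H5 β), and the regiodefined C3 enolate is trapped on oxygen by PhNTf2 as the C3=C4 enol triflate.

Step 15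
Reactants: 23 enol triflate
Product: 24 8β-(tert-butyldimethylsilyloxy)-1αH,5βH,7αH-guai-3-en-10β-ol
Conditions: Pd(OAc)2 (cat.), PPh3, n-Bu3N, HCO2H, DMF, 60 °C
Reagents that add atoms: none
Why: Palladium-catalysed formate reduction of the enol triflate (oxidative addition, formate-to-hydride exchange, reductive elimination) replaces the triflate by hydrogen and leaves the C3=C4 double bond in place without touching a stereocentre.

Step 16
Reactants: 24 silyloxy alkenol
Product: 25 1αH,5βH,7αH-guai-3-ene-8β,10β-diol
Conditions: TBAF, AcOH, THF, rt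
Reagents that add atoms: none
Why: Fluoride-mediated desilylation frees the C8 hydroxyl, and the tertiary alcohol and the trisubstituted alkene are inert to it.

Step 17
Reactants: 25 diol; 26 3,4-dimethoxybenzoyl chloride
Product: 27 10β-hydroxy-1αH,5βH,7αH-guai-3-en-8β-yl 3,4-dimethoxybenzoate
Conditions: 26, Et3N, DMAP (cat.), CH2Cl2, rt to 40 °C
Reagents that add atoms: 3,4-dimethoxybenzoyl chloride (26), COc1ccc(C(Cl)=O)cc1OC
Why: DMAP-catalysed acylation with the acid chloride esterifies the secondary C8 hydroxyl with retention, while the tertiary C10 hydroxyl is too hindered to react.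

Step 18
Reactants: 27 veratrate
Product: 28 3α,4α-epoxy-10β-hydroxy-1αH,5βH,7αH-guaian-8β-yl 3,4-dimethoxybenzoate (CNP0304846.1)
Conditions: dimethyldioxirane, acetone, 0 °C
Reagents that add atoms: dimethyldioxirane, CC1(C)OO1
Why: Epoxidation of the trisubstituted C3=C4 alkene with neutral dimethyldioxirane should take place on the α face, because the β face beside C4 and C5 is screened by the axial C10 hydroxyl and the C7 and C8 substituents, and the acid-free medium keeps the C10 hydroxyl from opening the new epoxide.

Compound list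
1 | (R)-carvone, (5R)-2-methyl-5-(prop-1-en-2-yl)cyclohex-2-en-1-one | CC1=CC[C@H](CC1=O)C(C)=C | starting material
2 | (R)-carvotanacetone, (5R)-2-methyl-5-(propan-2-yl)cyclohex-2-en-1-one | CC1=CC[C@H](CC1=O)C(C)C | intermediate
3 | trimethylsilyl dienol ether, (5R)-2-methyl-5-(propan-2-yl)-1-(trimethylsilyloxy)cyclohexa-1,3-diene | C[Si](C)(C)OC1=C(C)C=C[C@@H](C(C)C)C1 | intermediate
4 | (4R,5R)-4-hydroxy-2-methyl-5-(propan-2-yl)cyclohex-2-en-1-one, hydroxyl trans to isopropyl | O[C@H]1C=C(C)C(=O)C[C@@H]1C(C)C | intermediate
5 | (1S,6R)-3-methyl-4-oxo-6-(propan-2-yl)cyclohex-2-en-1-yl 4-nitrobenzoate, ester cis to isopropyl | O=C(O[C@@H]1C=C(C)C(=O)C[C@@H]1C(C)C)c1ccc(cc1)[N+](=O)[O-] | intermediate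
6 | (4S,5R)-4-hydroxy-2-methyl-5-(propan-2-yl)cyclohex-2-en-1-one, hydroxyl cis to isopropyl | O[C@@H]1C=C(C)C(=O)C[C@@H]1C(C)C | intermediate
7 | (4S,5R)-4-(tert-butyldimethylsilyloxy)-2-methyl-5-(propan-2-yl)cyclohex-2-en-1-one | CC(C)(C)[Si](C)(C)O[C@@H]1C=C(C)C(=O)C[C@@H]1C(C)C | intermediate
8 | triethylsilyl enol ether of (4R,5R)-4-(tert-butyldimethylsilyloxy)-2-methyl-5-(propan-2-yl)cyclohexanone (cis), double bond toward the methyl-bearing carbon | CC(C)(C)[Si](C)(C)O[C@@H]1CC(C)=C(O[Si](CC)(CC)CC)C[C@@H]1C(C)C | intermediate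
9 | diiodomethane | ICI | starting material
10 | siloxycyclopropane, 4-(tert-butyldimethylsilyloxy)-6-methyl-3-(propan-2-yl)-1-(triethylsilyloxy)bicyclo[4.1.0]heptane, C3 and C4 as in 8, either face of the cyclopropane | CC(C)(C)[Si](C)(C)O[C@@H]1CC2(C)CC2(O[Si](CC)(CC)CC)C[C@@H]1C(C)C | intermediate
11 | β-chloro ketone, (5R,6R)-5-(tert-butyldimethylsilyloxy)-3-chloro-3-methyl-6-(propan-2-yl)cycloheptan-1-one, either configuration at C3 | CC(C)(C)[Si](C)(C)O[C@@H]1CC(C)(Cl)CC(=O)C[C@@H]1C(C)C | intermediate
12 | (5R,6R)-5-(tert-butyldimethylsilyloxy)-3-methyl-6-(propan-2-yl)cyclohept-2-en-1-one | CC(C)(C)[Si](C)(C)O[C@@H]1CC(C)=CC(=O)C[C@@H]1C(C)C | intermediate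
13 | 1-bromobutan-2-one | CCC(=O)CBr | starting material
14 | pyrrolidine dienamine, 1-[5-(tert-butyldimethylsilyloxy)-3-methyl-6-(propan-2-yl)cyclohepta-1,3-dien-1-yl]pyrrolidine, C7 and C8 as in 12 | CC(C)(C)[Si](C)(C)O[C@@H]1C=C(C)C=C(N2CCCC2)C[C@@H]1C(C)C | intermediate
15 | iminium bromide, C1-(2-oxobutyl) pyrrolidinium salt of 16 | CC(C)(C)[Si](C)(C)O[C@@H]1CC(C)=C(CC(=O)CC)C(=[N+]2CCCC2)C[C@@H]1C(C)C.[Br-] | intermediate
16 | (5R,6R)-5-(tert-butyldimethylsilyloxy)-3-methyl-2-(2-oxobutyl)-6-(propan-2-yl)cyclohept-2-en-1-one | CC(C)(C)[Si](C)(C)O[C@@H]1CC(C)=C(CC(=O)CC)C(=O)C[C@@H]1C(C)C | intermediate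
17 | 8β-(tert-butyldimethylsilyloxy)-7αH-guaia-1(10),4-dien-3-one | CC(C)(C)[Si](C)(C)O[C@@H]1CC(C)=C2CC(=O)C(C)=C2C[C@@H]1C(C)C | intermediate
18 | 8β-hydroxy-7αH-guaia-1(10),4-dien-3-one | O[C@@H]1CC(C)=C2CC(=O)C(C)=C2C[C@@H]1C(C)C | intermediate
19 | 1β,10β-epoxy-8β-hydroxy-7αH-guai-4-en-3-one | O[C@@H]1C[C@]2(C)O[C@@]23CC(=O)C(C)=C3C[C@@H]1C(C)C | intermediate
20 | 8β,10β-dihydroxy-1αH,7αH-guai-4-en-3-one | O[C@@H]1C[C@](C)(O)[C@@H]2CC(=O)C(C)=C2C[C@@H]1C(C)C | intermediate
21 | 8β-(tert-butyldimethylsilyloxy)-10β-hydroxy-1αH,7αH-guai-4-en-3-one | CC(C)(C)[Si](C)(C)O[C@@H]1C[C@](C)(O)[C@@H]2CC(=O)C(C)=C2C[C@@H]1C(C)C | intermediate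
22 | dilithium enolate alkoxide of the 1αH,5βH ketone (C3 enolate, C10 alkoxide) | CC(C)(C)[Si](C)(C)O[C@@H]1C[C@](C)(O[Li])[C@@H]2CC(O[Li])=C(C)[C@H]2C[C@@H]1C(C)C | intermediate
23 | 8β-(tert-butyldimethylsilyloxy)-10β-hydroxy-1αH,5βH,7αH-guai-3-en-3-yl trifluoromethanesulfonate | CC(C)(C)[Si](C)(C)O[C@@H]1C[C@](C)(O)[C@@H]2CC(OS(=O)(=O)C(F)(F)F)=C(C)[C@H]2C[C@@H]1C(C)C | intermediate
24 | 8β-(tert-butyldimethylsilyloxy)-1αH,5βH,7αH-guai-3-en-10β-ol | CC(C)(C)[Si](C)(C)O[C@@H]1C[C@](C)(O)[C@@H]2CC=C(C)[C@H]2C[C@@H]1C(C)C | intermediate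
25 | 1αH,5βH,7αH-guai-3-ene-8β,10β-diol | O[C@@H]1C[C@](C)(O)[C@@H]2CC=C(C)[C@H]2C[C@@H]1C(C)C | intermediate
26 | 3,4-dimethoxybenzoyl chloride | COc1ccc(C(Cl)=O)cc1OC | starting material
27 | 10β-hydroxy-1αH,5βH,7αH-guai-3-en-8β-yl 3,4-dimethoxybenzoate | COc1ccc(C(=O)O[C@@H]2C[C@](C)(O)[C@@H]3CC=C(C)[C@H]3C[C@@H]2C(C)C)cc1OC | intermediate
28 | 3α,4α-epoxy-10β-hydroxy-1αH,5βH,7αH-guaian-8β-yl 3,4-dimethoxybenzoate (CNP0304846.1) | COc1ccc(C(=O)O[C@@H]2C[C@](C)(O)[C@@H]3C[C@H]4O[C@@]4(C)[C@H]3C[C@@H]2C(C)C)cc1OC | target

Total step count: 18 steps.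
Longest linear sequence: 18 steps, from 1 to 28; 9, 13 and 26 are bought.

Steps most likely to fail

Step 12 (formate hydrogenolysis of the alkenyl oxirane). Ionisation of the fully substituted allylic C–O bond may be slow, hydride may be delivered to C4 instead of C1, or β-hydride elimination toward the C15 methyl group may compete.

Step 8 (dienamine alkylation). N-alkylation of the dienamine, alkylation at the γ-carbon C9, or formation of the cross-conjugated dienamine toward C6 may erode regiocontrol. The fallback sets out from 12 and comes back at 16. The thermodynamic potassium dienolate of 12 (KOt-Bu, t-BuOH, rt) would be alkylated at C1 with 1-bromobut-2-yne, a propargylic halide with no enolisable carbonyl, and left to re-conjugate to the butynyl enone F1. Gold-catalysed hydration ((Ph3P)AuNTf2, H2O, 1,4-dioxane) with participation of the C5 carbonyl would place the new carbonyl on C3 and give 16.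

Step 7 (key step). The C8 silyl ether may be lost under the Lewis-acidic iron chloride, the external cyclopropane bond may be cleaved in place of the internal one, or dehydrochlorination may stop short of conjugation. The fallback sets out from 8 and comes back at 12. Dibromocarbene (CHBr3, KOt-Bu, pentane, −20 °C) would add to the enol silane to give the dibromocyclopropane F2. Warming in toluene would open it by ionic cyclopropyl-to-allyl ring enlargement, with loss of bromide and of the silyl group, to the 2-bromo cycloheptenone F3. Hydrodebromination (Pd(PPh3)4 cat., n-Bu3SnH, THF, rt) would give 12.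

Further compounds
F1 | step 8 | (5R,6R)-2-(but-2-yn-1-yl)-5-(tert-butyldimethylsilyloxy)-3-methyl-6-(propan-2-yl)cyclohept-2-en-1-one | CC(C)(C)[Si](C)(C)O[C@@H]1CC(C)=C(CC#CC)C(=O)C[C@@H]1C(C)C
F2 | step 7 | 7,7-dibromo-4-(tert-butyldimethylsilyloxy)-6-methyl-3-(propan-2-yl)-1-(triethylsilyloxy)bicyclo[4.1.0]heptane, C3 and C4 as in 8 | CC(C)(C)[Si](C)(C)O[C@@H]1CC2(C)C(Br)(Br)C2(O[Si](CC)(CC)CC)C[C@@H]1C(C)C
F3 | step 7 | (5R,6R)-2-bromo-5-(tert-butyldimethylsilyloxy)-3-methyl-6-(propan-2-yl)cyclohept-2-en-1-one | CC(C)(C)[Si](C)(C)O[C@@H]1CC(C)=C(Br)C(=O)C[C@@H]1C(C)C
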